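**Plan**

- Retrosynthesis: the six O‑benzyl bonds are cut first, then the aryl–vinyl bond at ring D, then C4–C4a of ring C, then the O1–C8a aryl ether bond, then the C2–H and oxirane C–O bonds, and last the C3–C4 bond (as a chalcone C=C).
- Enabling feature: C4 is benzylic to ring D, whose two oxygens sit ortho and para to the carbon that bears C4, and its neighbour C3 carries the hydroxyl. C4a lies para to O7 and ortho to O1 of ring A. A C3–C4 epoxide and a ring A aryl ether on C2 therefore pair an easily opened electrophile with a well‑placed arene nucleophile.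
- Forward: the ring D aldehyde and the ring B ketone give the C2–C3–C4 chain, which is epoxidised and reduced; ring A is attached through O1; ring C then closes at C4–C4a; the styryl arm is added by Heck coupling; global debenzylation ends the route.
- Stereochemistry: peptide‑controlled epoxidation fixes C3 and C4 of the oxirane, chelation‑controlled hydride addition sets C2 relative to it, O‑arylation leaves C2 untouched, anti opening of the trans‑epoxide inverts C4 to the 3,4‑trans flavan, and the Heck reaction gives the E‑alkene.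

Key step: step 9

Remark: the target is read as the (2R,3S,4S), 2,3‑trans‑3,4‑trans flavan‑3‑ol with an (E)‑stilbene; the change of CIP letter at the oxirane carbon next to C2 in 7, 8 and 13 comes from priority changes only, not from inversion.

Step 1
Reactants: 1 5‑bromoresorcinol
Product: 2 1,3‑bis(benzyloxy)‑5‑bromobenzene
Conditions: BnBr, K2CO3, DMF, 60 °C
Reagents that add atoms: benzyl bromide, BrCc1ccccc1
Why: Williamson ether synthesis, in which both phenoxides are alkylated by SN2 at the benzylic halide to give ethers that tolerate the later basic, hydridic and weakly acidic steps.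

Step 2
Reactants: 2 1,3‑bis(benzyloxy)‑5‑bromobenzene
Product: 4 2,4‑bis(benzyloxy)‑6‑bromobenzaldehyde, via aryl iminium chloride 3 (not isolated)
Conditions: POCl3, DMF, 0 → 90 °C; then aq. NaOAc, rt
Reagents that add atoms: N,N‑dimethylformamide, CN(C)C=O (formyl carbon); water, O (carbonyl oxygen)
Why: Vilsmeier–Haack formylation, in which the chloroiminium ion attacks the ring carbon that is para to one benzyloxy group and ortho to the other (next to bromine), the site known to be preferred in the dimethyl ether analogue over the carbon between the two ethers, and the iminium salt is hydrolysed on work‑up.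

Step 3
Reactants: 4 2,4‑bis(benzyloxy)‑6‑bromobenzaldehyde; 5 4'‑(benzyloxy)acetophenone
Product: 6 (E)‑1‑[4‑(benzyloxy)phenyl]‑3‑[2,4‑bis(benzyloxy)‑6‑bromophenyl]prop‑2‑en‑1‑one
Conditions: KOH, EtOH/THF, rt → 40 °C
Reagents that add atoms: none
Why: Claisen–Schmidt condensation of a non‑enolisable aldehyde with the methyl ketone, where E1cB loss of water from the aldol gives the conjugated E‑enone and so forms the future C3–C4 bond.

Step 4
Reactants: 6 the chalcone
Product: 7 [4‑(benzyloxy)phenyl]{(2S,3R)‑3‑[2,4‑bis(benzyloxy)‑6‑bromophenyl]oxiran‑2‑yl}methanone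
Conditions: poly‑D‑leucine (from D‑leucine N‑carboxyanhydride), urea–H2O2, DBU, THF, rt
Reagents that add atoms: hydrogen peroxide (used as its urea adduct), OO
Why: Juliá–Colonna epoxidation, a Weitz–Scheffer conjugate addition of hydroperoxide inside the helical peptide that turns the E‑enone into the trans‑epoxide; poly‑L‑leucine is known to give (2R,3S)‑chalcone oxides, so the D‑peptide should give the (2S,3R) enantiomer, and the basic medium spares the acid‑labile benzylic C–O bond next to ring D.

Step 5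
Reactants: 7 the epoxy ketone
Product: 8 (R)‑[4‑(benzyloxy)phenyl]{(2R,3R)‑3‑[2,4‑bis(benzyloxy)‑6‑bromophenyl]oxiran‑2‑yl}methanol (erythro)
Conditions: Zn(BH4)2 (ethereal solution), Et2O, −30 °C; then aq. NH4Cl
Reagents that add atoms: none
Why: chelation‑controlled hydride reduction of an α,β‑epoxy ketone, in which zinc bridges the carbonyl and oxirane oxygens and hydride adds to the face turned away from the ring D‑bearing oxirane carbon, which should give the erythro (anti) alcohol and so the R configuration at the future C2.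

Step 6
Reactants: 9 3‑iodophenol
Product: 10 1‑(benzyloxy)‑3‑iodobenzene
Conditions: BnBr, K2CO3, acetone, reflux
Reagents that add atoms: benzyl bromide, BrCc1ccccc1
Why: Williamson ether synthesis by SN2 of the phenoxide on benzyl bromide.

Step 7
Reactants: 10 1‑(benzyloxy)‑3‑iodobenzene
Product: 12 [3‑(benzyloxy)phenyl](2,4,6‑trimethoxyphenyl)iodonium tosylate, via hydroxy(tosyloxy)iodoarene 11 (not isolated)
Conditions: mCPBA, TsOH·H2O, MeCN, 77 °C; then 1,3,5‑trimethoxybenzene, 77 °C
Reagents that add atoms: 1,3,5‑trimethoxybenzene, COc1cc(OC)cc(OC)c1; p‑toluenesulfonic acid, Cc1ccc(cc1)S(=O)(=O)O (counter‑ion); mCPBA, OOC(=O)c1cccc(Cl)c1 (hydroxy oxygen of 11 only)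
Why: one‑pot diaryliodonium synthesis, in which the aryl iodide is oxidised to trivalent iodine and the resulting electrophile substitutes the very electron‑rich trimethoxybenzene, which then serves as a non‑transferred dummy ligand.

Step 8
Reactants: 8 the erythro epoxy alcohol; 12 the iodonium tosylate
Product: 13 (2S,3R)‑2‑{(R)‑[3‑(benzyloxy)phenoxy][4‑(benzyloxy)phenyl]methyl}‑3‑[2,4‑bis(benzyloxy)‑6‑bromophenyl]oxirane
Conditions: NaH, toluene, 0 °C → rt
Reagents that add atoms: none
Why: metal‑free O‑arylation of an alkoxide with a diaryliodonium salt (ligand exchange at iodine, then ligand coupling that transfers the less electron‑rich 3‑(benzyloxy)phenyl group), which never breaks the carbinol C–O bond and so keeps C2, while any ketone 7 formed by competing oxidation can be returned through step 5.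

Step 9
Reactants: 13 the erythro trans‑epoxy aryl ether
Product: 14 (2R,3S,4S)‑7‑(benzyloxy)‑2‑[4‑(benzyloxy)phenyl]‑4‑[2,4‑bis(benzyloxy)‑6‑bromophenyl]chroman‑3‑ol
Conditions: (CF3)2CHOH/CH2Cl2 (4:1), 0 °C → rt
Reagents that add atoms: none
Why: Hydrogen bonding of the fluoroalcohol to the oxirane oxygen lengthens the C4–O bond, whose positive charge is taken up by the ortho and para benzyloxy groups of ring D; the ring A carbon para to the 7‑benzyloxy group and ortho to the ether oxygen then attacks C4 from the side opposite the departing oxygen and rearomatises by proton loss. The closest known reaction type is the intramolecular Friedel–Crafts epoxide–arene cyclisation of aryl glycidyl ethers to chroman‑3‑ols, promoted by fluoroalcohols or by Lewis acids such as AuCl3. Ring C closes in the 6‑endo‑tet mode, which beats 5‑exo attack at C3 because only C4 is benzylic. The new stereocentre C4 is set by inversion at the trans‑epoxide carbon, which gives the 3,4‑trans (4S) arrangement while C2 (R) and C3 (S) are not touched; should the bond ionise fully, chair‑like closure with ring D equatorial leads to the same isomer. The step needs C4 over C3 (secured by ring D donation) and C4a over the ring A carbon between the two oxygens (secured by para activation and lower crowding). It also needs epoxide opening to outrun heterolysis of the C2–O ether or a 1,2‑hydride shift, which is secured by mild hydrogen‑bond activation without a Lewis acid and by the tethered arene being the nearest nucleophile.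

Step 10
Reactants: 15 3,4‑bis(benzyloxy)benzaldehyde
Product: 16 3,4‑bis(benzyloxy)styrene
Conditions: Ph3PCH3Br, KOtBu, THF, 0 °C → rt
Reagents that add atoms: methyltriphenylphosphonium bromide, C[P+](c1ccccc1)(c1ccccc1)c1ccccc1.[Br-]
Why: Wittig methylenation of an aromatic aldehyde with the unstabilised ylide.

Step 11
Reactants: 14 the bromoflavanol; 16 3,4‑bis(benzyloxy)styrene
Product: 17 (2R,3S,4S)‑7‑(benzyloxy)‑2‑[4‑(benzyloxy)phenyl]‑4‑{2,4‑bis(benzyloxy)‑6‑[(E)‑2‑[3,4‑bis(benzyloxy)phenyl]ethenyl]phenyl}chroman‑3‑ol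
Conditions: Pd(OAc)2, P(o‑tol)3, Et3N, DMF, 100 °C
Reagents that add atoms: none
Why: Mizoroki–Heck reaction, in which zerovalent palladium inserts into the C–Br bond (meta to both ring D ethers), the styrene inserts with the aryl group going to its terminal carbon and syn β‑hydride elimination gives the E‑stilbene, while the amine base leaves the C3 hydroxyl un‑ionised so that aryl–oxygen coupling should not compete.

Step 12
Reactants: 17 the hexabenzyl ether
Product: 18 (2R,3S,4S)‑4‑{2‑[(E)‑2‑(3,4‑dihydroxyphenyl)ethenyl]‑4,6‑dihydroxyphenyl}‑2‑(4‑hydroxyphenyl)chromane‑3,7‑diol (CNP0170061.1)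
Conditions: BCl3, C6HMe5, CH2Cl2, −78 °C; then MeOH
Reagents that add atoms: none
Why: Lewis‑acid debenzylation with pentamethylbenzene as a non‑basic cation scavenger, which should take up the benzyl cations at low temperature before they reach the stilbene or the phenol rings, needs no hydrogen and so spares the alkene, and touches no stereocentre.

**Compound list**

1 | 5‑bromoresorcinol | Oc1cc(O)cc(Br)c1 | starting material
2 | 1,3‑bis(benzyloxy)‑5‑bromobenzene | Brc1cc(OCc2ccccc2)cc(OCc2ccccc2)c1 | intermediate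
3 | [2,4‑bis(benzyloxy)‑6‑bromophenyl]methylidene(dimethyl)iminium chloride | C[N+](C)=Cc1c(Br)cc(OCc2ccccc2)cc1OCc1ccccc1.[Cl-] | intermediate (not isolated)
4 | 2,4‑bis(benzyloxy)‑6‑bromobenzaldehyde | O=Cc1c(Br)cc(OCc2ccccc2)cc1OCc1ccccc1 | intermediate
5 | 4'‑(benzyloxy)acetophenone | CC(=O)c1ccc(OCc2ccccc2)cc1 | starting material
6 | (E)‑1‑[4‑(benzyloxy)phenyl]‑3‑[2,4‑bis(benzyloxy)‑6‑bromophenyl]prop‑2‑en‑1‑one | O=C(/C=C/c1c(Br)cc(OCc2ccccc2)cc1OCc1ccccc1)c1ccc(OCc2ccccc2)cc1 | intermediate
7 | [4‑(benzyloxy)phenyl]{(2S,3R)‑3‑[2,4‑bis(benzyloxy)‑6‑bromophenyl]oxiran‑2‑yl}methanone | c1ccccc1COc1ccc(C(=O)[C@H]2O[C@@H]2c2c(OCc3ccccc3)cc(OCc3ccccc3)cc2Br)cc1 | intermediate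
8 | (R)‑[4‑(benzyloxy)phenyl]{(2R,3R)‑3‑[2,4‑bis(benzyloxy)‑6‑bromophenyl]oxiran‑2‑yl}methanol | c1ccccc1COc1ccc([C@@H](O)[C@H]2O[C@@H]2c2c(OCc3ccccc3)cc(OCc3ccccc3)cc2Br)cc1 | intermediate
9 | 3‑iodophenol | Oc1cccc(I)c1 | starting material
10 | 1‑(benzyloxy)‑3‑iodobenzene | Ic1cccc(OCc2ccccc2)c1 | intermediate
11 | 1‑(benzyloxy)‑3‑[hydroxy(tosyloxy)iodo]benzene | OI(OS(=O)(=O)c1ccc(C)cc1)c1cccc(OCc2ccccc2)c1 | intermediate (not isolated)
12 | [3‑(benzyloxy)phenyl](2,4,6‑trimethoxyphenyl)iodonium tosylate | COc1cc(OC)c([I+]c2cccc(OCc3ccccc3)c2)c(OC)c1.Cc1ccc(cc1)S(=O)(=O)[O-] | intermediate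
13 | (2S,3R)‑2‑{(R)‑[3‑(benzyloxy)phenoxy][4‑(benzyloxy)phenyl]methyl}‑3‑[2,4‑bis(benzyloxy)‑6‑bromophenyl]oxirane | c1ccccc1COc1ccc([C@@H](Oc2cccc(OCc3ccccc3)c2)[C@H]2O[C@@H]2c2c(OCc3ccccc3)cc(OCc3ccccc3)cc2Br)cc1 | intermediate
14 | (2R,3S,4S)‑7‑(benzyloxy)‑2‑[4‑(benzyloxy)phenyl]‑4‑[2,4‑bis(benzyloxy)‑6‑bromophenyl]chroman‑3‑ol | c1ccccc1COc1ccc([C@H]2Oc3cc(OCc4ccccc4)ccc3[C@@H](c3c(OCc4ccccc4)cc(OCc4ccccc4)cc3Br)[C@@H]2O)cc1 | intermediate
15 | 3,4‑bis(benzyloxy)benzaldehyde | O=Cc1ccc(OCc2ccccc2)c(OCc2ccccc2)c1 | starting material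
16 | 3,4‑bis(benzyloxy)styrene | C=Cc1ccc(OCc2ccccc2)c(OCc2ccccc2)c1 | intermediate
17 | (2R,3S,4S)‑7‑(benzyloxy)‑2‑[4‑(benzyloxy)phenyl]‑4‑{2,4‑bis(benzyloxy)‑6‑[(E)‑2‑[3,4‑bis(benzyloxy)phenyl]ethenyl]phenyl}chroman‑3‑ol | c1ccccc1COc1ccc([C@H]2Oc3cc(OCc4ccccc4)ccc3[C@@H](c3c(OCc4ccccc4)cc(OCc4ccccc4)cc3/C=C/c3ccc(OCc4ccccc4)c(OCc4ccccc4)c3)[C@@H]2O)cc1 | intermediate
18 | (2R,3S,4S)‑4‑{2‑[(E)‑2‑(3,4‑dihydroxyphenyl)ethenyl]‑4,6‑dihydroxyphenyl}‑2‑(4‑hydroxyphenyl)chromane‑3,7‑diol | Oc1ccc([C@H]2Oc3cc(O)ccc3[C@@H](c3c(O)cc(O)cc3/C=C/c3ccc(O)c(O)c3)[C@@H]2O)cc1 | target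

**Step count**

Total: 12 steps. Longest linear sequence: 9 steps (steps 1, 2, 3, 4, 5, 8, 9, 11, 12).

**Steps most likely to fail**

Step 8 (O‑arylation). The hindered secondary benzylic alkoxide may be oxidised by the iodonium salt back to ketone 7, may suffer base‑induced epoxide migration (Payne rearrangement) before it is arylated, or may couple too slowly. The fallback sets out from epoxy alcohol 8 and aryl iodide 10, which step 6 already provides. The two would be joined by copper‑catalysed Ullmann‑type etherification (CuI, 3,4,7,8‑tetramethyl‑1,10‑phenanthroline, Cs2CO3, toluene, 80–110 °C). This is a cross‑coupling that likewise leaves the carbinol C–O bond intact and keeps the concentration of free alkoxide low. It comes back to the route at 13 and makes no new compound (F0).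

Step 9 (ring closure). A 1,2‑hydride shift in the opening epoxide (Meinwald‑type rearrangement to a C3 ketone) or heterolysis of the C2–O aryl ether may outrun the closure, or a long‑lived cation may close with poor facial selectivity. The fallback sets out from 13 and separates epoxide opening from C–C bond formation. Thiolysis at the benzylic carbon with benzyl mercaptan in CF3CH2OH at 0 °C would give (1R,2R,3RS)‑1‑[3‑(benzyloxy)phenoxy]‑1‑[4‑(benzyloxy)phenyl]‑3‑(benzylsulfanyl)‑3‑[2,4‑bis(benzyloxy)‑6‑bromophenyl]propan‑2‑ol F1. Its C–S bond would then be ionised with AgBF4 in CH2Cl2 at −40 °C, the established thiophilic way of generating flavan C4 cations for arylation. Ring A should close onto C4 to give the all‑equatorial 3,4‑trans isomer, which is 14, where the route is rejoined.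

Step 12 (global debenzylation). Under BCl3 the electron‑rich stilbene may take up HCl or benzyl cations or lose its E geometry, and cleavage of six ethers in one operation may stall. The fallback sets out from 14 and exchanges the protecting groups before any alkene is present. Debenzylation of 14 (BCl3, C6HMe5, CH2Cl2, −78 °C) would give (2R,3S,4S)‑4‑(2‑bromo‑4,6‑dihydroxyphenyl)‑2‑(4‑hydroxyphenyl)chromane‑3,7‑diol F2. Acetylation (Ac2O, pyridine) would give its pentaacetate F3. Heck coupling of F3 with commercial 3,4‑diacetoxystyrene (Pd(OAc)2, P(o‑tol)3, Et3N, DMF, 100 °C) would give the heptaacetate of the target F4. Methanolysis (K2CO3, MeOH, 0 °C, under argon) then comes back to the route at 18, with no Lewis acid ever meeting the stilbene.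

**Further compounds**

F0 | step 8 | none | none
F1 | step 9 | (1R,2R,3RS)‑1‑[3‑(benzyloxy)phenoxy]‑1‑[4‑(benzyloxy)phenyl]‑3‑(benzylsulfanyl)‑3‑[2,4‑bis(benzyloxy)‑6‑bromophenyl]propan‑2‑ol | c1ccccc1COc1ccc([C@@H](Oc2cccc(OCc3ccccc3)c2)[C@@H](O)C(SCc2ccccc2)c2c(OCc3ccccc3)cc(OCc3ccccc3)cc2Br)cc1
F2 | step 12 | (2R,3S,4S)‑4‑(2‑bromo‑4,6‑dihydroxyphenyl)‑2‑(4‑hydroxyphenyl)chromane‑3,7‑diol | Oc1ccc([C@H]2Oc3cc(O)ccc3[C@@H](c3c(O)cc(O)cc3Br)[C@@H]2O)cc1
F3 | step 12 | (2R,3S,4S)‑3,7‑diacetoxy‑2‑(4‑acetoxyphenyl)‑4‑(2,4‑diacetoxy‑6‑bromophenyl)chromane | CC(=O)Oc1ccc([C@H]2Oc3cc(OC(C)=O)ccc3[C@@H](c3c(OC(C)=O)cc(OC(C)=O)cc3Br)[C@@H]2OC(C)=O)cc1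
F4 | step 12 | (2R,3S,4S)‑3,7‑diacetoxy‑2‑(4‑acetoxyphenyl)‑4‑{2,4‑diacetoxy‑6‑[(E)‑2‑(3,4‑diacetoxyphenyl)ethenyl]phenyl}chromane | CC(=O)Oc1ccc([C@H]2Oc3cc(OC(C)=O)ccc3[C@@H](c3c(OC(C)=O)cc(OC(C)=O)cc3/C=C/c3ccc(OC(C)=O)c(OC(C)=O)c3)[C@@H]2OC(C)=O)cc1
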